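We chose to judge the eta flask by where the zeta flask stopped, not by how fast it began. The eta flask repeats the zeta charge.

| setting | zeta | theta | eta |
|---|---|---|---|
| starting material | 80.0 mM | 120 mM | 80.0 mM |
| partner | 96.0 mM | 96.0 mM | 96.0 mM |
| time |  |  | 12 min |

| zeta run: time / min | zeta run: [product] / mM | theta run: time / min | theta run: [product] / mM |
|---|---|---|---|
| 1.2 | 13.5 | 1.2 | 17.1 |
| 2.5 | 22.2 | 2.5 | 28.2 |
| 3.7 | 24.4 | 3.7 | 30.0 |
| 5.0 | 26.0 | 5.0 | 32.7 |
| 6.2 | 25.9 | 6.2 | 33.3 |

(standard deviation of a reading: 0.6 mM)

- apparent order in [starting material] of the starting rate, round the charge of the zeta run (the rate where two percent of its starting material have turned into product) (one fixed amount of product, the same in the runs compared)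
- product in the eta run at 12 min, as a share of the starting material charged

- Overall: starting material + partner -> product.
- Constant volume, constant temperature.
- "The second partner" is partner.
- An order is taken over about fifteen percent of the charge, up and down.

The last two readings of the zeta run lie level, with a mean of 25.9 mM, and those of the theta run average 33.0 mM. The zeta level lies below the charge of either reactant. The theta run had 1.50 times the starting material and the same partner, yet its level is 1.27 times higher. Divided by the charge, these levels give 32.4% for the zeta run and 27.5% for the theta run. We call this level over the starting material charged the stopping share, the plateau yield. The theta run stops at a smaller share than the zeta run, and we read that as a loss of starting material that grows faster than the charge.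

That fall in the share makes product rise as the charge to the power 0.593. The first readings stand in the ratio 1.27, close to the ratio of the levels, so we take this power as the order. For the eta run at 12 min, we commit to the zeta stopping share.

The forecast gives 0.62 and 32.5%, an order above ours. Its ground is that “theta/zeta stays at about 1.27 at every time point”.

    starting material + partner → intermediate (3.690 M⁻¹ min⁻¹)
    intermediate → product (2.520 min⁻¹)
    starting material → decomposed substrate (0.2814 min⁻¹)
    2 starting material → homo dimer (4.584 M⁻¹ min⁻¹)

The flask gives an order of 0.61, and the eta run reaches 33.7%, 1.3 percentage points above the zeta stopping share of 32.4%. The theta stopping share of 27.5% lies a little above a quarter of its charge, and that run comes to this mark at 3.31 min, later than the zeta run at 2.20 min. The eta run stands at 33.7% at 12 min because of two paths acting together: without the path to decomposed substrate it reaches 48.5%, and without the path to homo dimer 49.3%.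

The earlier runs and the new flask are simulated on assumed constants; the scatter is artificial.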